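C7 is the carbinol carbon on ring A (the 4-hydroxy-3,5-dimethoxyphenyl ring), C8 carries the aryl ether oxygen to ring B (the 2,6-dimethoxy-4-(E)-propenylphenyl ring), and C9 is the methyl group.
Feature and cuts: C7 and C8 are adjacent oxygen-bearing stereocentres, so the C7–C8 bond is cut as an aldol, with C7 the formyl carbon of a ring A aldehyde and C8–C9 an aryloxythioacetate enolate equivalent. The other cuts are C9–H (methyl back to thioester), C9–S, the bond from the ring B oxygen to C8 (phenol plus bromoacetic acid) and the ring A O–Si bond.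
Forward order: no ring is formed. The ring B phenol becomes the aryloxyacetic acid, the S-ethyl thioester and then the Z silyl ketene acetal, which is joined at C7–C8 to O-silylated syringaldehyde. C9 then goes from thioester through CH2OH and CH2OTs to CH3, and the ring A phenol is freed last.
Stereochemistry: 7R and 8S (erythro, anti) both arise in the aldol. The Sn(OTf)2 complex of an (S)-proline-derived diamine selects the aldehyde face, and the tin-coordinating aryloxy group of the Z ketene acetal sets the anti topicity. The E-propenyl group comes with the starting phenol, and no later step touches C7, C8 or the alkene.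

Key step: step 5

Assumption: phenol 1 is used as the commercial, geometrically pure E isomer, and the ketene acetal descriptor follows sulfur > oxygen, so Z means aryloxy cis to SEt.

Step 1
Reactants: 1 (E)-2,6-dimethoxy-4-(prop-1-enyl)phenol; 2 bromoacetic acid
Product: 3 2-[2,6-dimethoxy-4-((E)-prop-1-enyl)phenoxy]acetic acid
Conditions: NaOH (aq, 3 equiv), H2O, 90 °C, Ar; then HCl (aq), 0 °C
Reagents that add atoms: none
Why: Williamson ether synthesis: under argon the sodium phenoxide of 1 displaces bromide from sodium bromoacetate in an SN2 reaction at a primary carbon, the classical route to aryloxyacetic acids, and neither the methyl ethers nor the E-propenyl group react with hot aqueous base.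

Step 2
Reactants: 3 2-[2,6-dimethoxy-4-((E)-prop-1-enyl)phenoxy]acetic acid; 4 ethanethiol
Product: 5 S-ethyl 2-[2,6-dimethoxy-4-((E)-prop-1-enyl)phenoxy]ethanethioate
Conditions: DCC, DMAP (cat.), CH2Cl2, 0 °C → rt
Reagents that add atoms: none
Why: Steglich-type DCC/DMAP coupling: the O-acylisourea, relayed by DMAP as an acylpyridinium ion, is intercepted by the thiol to give the thioester, the acid has no stereocentre to lose, and nothing else in 3 is acylated or attacked by the thiol under these non-radical conditions.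

Step 3
Reactants: 5 S-ethyl 2-[2,6-dimethoxy-4-((E)-prop-1-enyl)phenoxy]ethanethioate
Product: 7 (Z)-1-(ethylthio)-1-(trimethylsilyloxy)-2-[2,6-dimethoxy-4-((E)-prop-1-enyl)phenoxy]ethene, via lithium enolate 6 (not isolated)
Conditions: LiN(iPr)2, THF, −78 °C; then Me3SiCl, −78 °C → rt; pentane, filtration under Ar
Reagents that add atoms: chlorotrimethylsilane, C[Si](C)(C)Cl
Why: Kinetic α-deprotonation of a thioester with LiN(iPr)2 at −78 °C followed by O-silylation is the standard entry to thioester silyl ketene acetals; the cyclic deprotonation transition state should place the aryloxy group trans to O–Li and hence cis to sulfur (Z), the product is taken on after non-aqueous work-up, and its geometry is to be checked by NOE.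

Step 4
Reactants: 8 syringaldehyde (4-hydroxy-3,5-dimethoxybenzaldehyde)
Product: 9 3,5-dimethoxy-4-(triisopropylsilyloxy)benzaldehyde
Conditions: iPr3SiCl, imidazole, DMF, rt
Reagents that add atoms: chlorotriisopropylsilane, CC(C)[Si](Cl)(C(C)C)C(C)C
Why: Imidazole-mediated O-silylation of a phenol: the para-formyl group makes the hindered syringyl hydroxyl acidic enough to be silylated, and the triisopropylsilyl ether is chosen because it should survive Sn(OTf)2, LiAlH4, TsCl/pyridine and LiBHEt3 yet leave with fluoride.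

Step 5
Reactants: 7 (Z)-1-(ethylthio)-1-(trimethylsilyloxy)-2-[2,6-dimethoxy-4-((E)-prop-1-enyl)phenoxy]ethene; 9 3,5-dimethoxy-4-(triisopropylsilyloxy)benzaldehyde
Product: 11 S-ethyl (2R,3R)-2-[2,6-dimethoxy-4-((E)-prop-1-enyl)phenoxy]-3-[3,5-dimethoxy-4-(triisopropylsilyloxy)phenyl]-3-hydroxypropanethioate, via O-trimethylsilyl aldol adduct 10 (not isolated)
Conditions: Sn(OTf)2 (1.0 equiv), (S)-1-ethyl-2-(piperidin-1-ylmethyl)pyrrolidine (1.2 equiv), Bu2Sn(OAc)2 (1.1 equiv), CH2Cl2, −78 °C; NaHCO3 (aq); then citric acid, THF–H2O, 0 °C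
Reagents that add atoms: none
Why: Proposed new method: the diamine-chelated Sn(OTf)2 (divalent tin) binds the formyl oxygen of 9 and ketene acetal 7 adds through an open transition state, silyl transfer giving the O-silyl aldol 10, which mild acid converts to 11. The closest known reaction is the Sn(OTf)2/chiral diamine/Bu2Sn(OAc)2-promoted asymmetric Mukaiyama aldol of the α-benzyloxy analogue of 7, which is anti-selective; an α-aryloxy donor has not been used in it and its ether oxygen is a weaker donor, which is why the step is a proposal. No ring is closed; only the C7–C8 bond forms. C7 (C3 of the thioester) is set by the (S)-diamine–tin complex, which by analogy should expose the si face of the aldehyde and give 3R, and C8 (C2) is set by the orientation of the Z ketene acetal, whose aryloxy oxygen, helped by an ortho methoxy group, is expected to coordinate tin and turn the donor so that the anti (2R) isomer results. The step needs anti over syn and si over re selectivity and attack at the aldehyde in preference to the propenyl arene; the geometric purity of 7, the chelating 2,6-dimethoxyphenoxy group, the amine-buffered promoter and −78 °C are what should secure them.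

Step 6
Reactants: 11 S-ethyl (2R,3R)-2-[2,6-dimethoxy-4-((E)-prop-1-enyl)phenoxy]-3-[3,5-dimethoxy-4-(triisopropylsilyloxy)phenyl]-3-hydroxypropanethioate
Product: 12 (1R,2S)-2-[2,6-dimethoxy-4-((E)-prop-1-enyl)phenoxy]-1-[3,5-dimethoxy-4-(triisopropylsilyloxy)phenyl]propane-1,3-diol
Conditions: LiAlH4, THF, −78 → 0 °C; then H2O, NaOH (aq)
Reagents that add atoms: none
Why: Hydride reduction of a thioester to the primary alcohol with loss of ethanethiolate; at low temperature reduction of the aluminium aldolate should outrun retro-aldol cleavage and enolisation, so C7 and C8 are untouched (the C8 descriptor changes from R to S only because CH2OH ranks below the carbinol carbon), and the aryl silyl ether, methyl ethers and alkene are inert to LiAlH4.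

Step 7
Reactants: 12 (1R,2S)-2-[2,6-dimethoxy-4-((E)-prop-1-enyl)phenoxy]-1-[3,5-dimethoxy-4-(triisopropylsilyloxy)phenyl]propane-1,3-diol
Product: 13 (2S,3R)-2-[2,6-dimethoxy-4-((E)-prop-1-enyl)phenoxy]-3-[3,5-dimethoxy-4-(triisopropylsilyloxy)phenyl]-3-hydroxypropyl 4-methylbenzenesulfonate
Conditions: TsCl (1.1 equiv), pyridine, CH2Cl2, 0 °C
Reagents that add atoms: 4-methylbenzenesulfonyl chloride, Cc1ccc(cc1)S(Cl)(=O)=O
Why: Selective sulfonylation of the primary hydroxyl of a 1,3-diol: TsCl in pyridine at 0 °C reacts far faster with the unhindered CH2OH than with the secondary benzylic hydroxyl next to the aryloxy-bearing carbon, and no stereocentre is involved.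

Step 8
Reactants: 13 (2S,3R)-2-[2,6-dimethoxy-4-((E)-prop-1-enyl)phenoxy]-3-[3,5-dimethoxy-4-(triisopropylsilyloxy)phenyl]-3-hydroxypropyl 4-methylbenzenesulfonate
Product: 14 (1R,2S)-2-[2,6-dimethoxy-4-((E)-prop-1-enyl)phenoxy]-1-[3,5-dimethoxy-4-(triisopropylsilyloxy)phenyl]propan-1-ol
Conditions: LiBHEt3 (3 equiv), THF, 0 °C → rt
Reagents that add atoms: none
Why: SN2 displacement of a primary tosylate by hydride (sulfonate deoxygenation with LiBHEt3): the first equivalent deprotonates the C7 hydroxyl, the next hydride should attack the unhindered C9 faster than the alkoxide can close an oxetane, and C7, C8, the silyl ether and the alkene are not touched.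

Step 9
Reactants: 14 (1R,2S)-2-[2,6-dimethoxy-4-((E)-prop-1-enyl)phenoxy]-1-[3,5-dimethoxy-4-(triisopropylsilyloxy)phenyl]propan-1-ol
Product: 15 4-[(1R,2S)-2-[2,6-dimethoxy-4-((E)-prop-1-enyl)phenoxy]-1-hydroxypropyl]-2,6-dimethoxyphenol (CNP0174373.1)
Conditions: Bu4NF, AcOH, THF, 0 °C
Reagents that add atoms: none
Why: Fluoride cleavage of an aryl silyl ether driven by Si–F bond formation; acetic acid protonates the phenoxide as it forms so that the 4-hydroxybenzyl alcohol cannot eliminate to a quinone methide, and no stereocentre is affected.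

Compound list
1 | (E)-2,6-dimethoxy-4-(prop-1-enyl)phenol | C/C=C/c1cc(OC)c(O)c(OC)c1 | starting material
2 | bromoacetic acid | OC(=O)CBr | starting material
3 | 2-[2,6-dimethoxy-4-((E)-prop-1-enyl)phenoxy]acetic acid | C/C=C/c1cc(OC)c(OCC(=O)O)c(OC)c1 | intermediate
4 | ethanethiol | CCS | starting material
5 | S-ethyl 2-[2,6-dimethoxy-4-((E)-prop-1-enyl)phenoxy]ethanethioate | C/C=C/c1cc(OC)c(OCC(=O)SCC)c(OC)c1 | intermediate
6 | lithium (Z)-1-(ethylthio)-2-[2,6-dimethoxy-4-((E)-prop-1-enyl)phenoxy]ethen-1-olate (lithium enolate of 5) | CCS/C(=C\Oc1c(OC)cc(/C=C/C)cc1OC)O[Li] | intermediate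
7 | (Z)-1-(ethylthio)-1-(trimethylsilyloxy)-2-[2,6-dimethoxy-4-((E)-prop-1-enyl)phenoxy]ethene | CCS/C(=C\Oc1c(OC)cc(/C=C/C)cc1OC)O[Si](C)(C)C | intermediate
8 | syringaldehyde (4-hydroxy-3,5-dimethoxybenzaldehyde) | COc1cc(C=O)cc(OC)c1O | starting material
9 | 3,5-dimethoxy-4-(triisopropylsilyloxy)benzaldehyde | CC(C)[Si](Oc1c(OC)cc(C=O)cc1OC)(C(C)C)C(C)C | intermediate
10 | S-ethyl (2R,3R)-2-[2,6-dimethoxy-4-((E)-prop-1-enyl)phenoxy]-3-[3,5-dimethoxy-4-(triisopropylsilyloxy)phenyl]-3-(trimethylsilyloxy)propanethioate | C/C=C/c1cc(OC)c(O[C@@H](C(=O)SCC)[C@H](O[Si](C)(C)C)c2cc(OC)c(O[Si](C(C)C)(C(C)C)C(C)C)c(OC)c2)c(OC)c1 | intermediate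
11 | S-ethyl (2R,3R)-2-[2,6-dimethoxy-4-((E)-prop-1-enyl)phenoxy]-3-[3,5-dimethoxy-4-(triisopropylsilyloxy)phenyl]-3-hydroxypropanethioate | C/C=C/c1cc(OC)c(O[C@@H](C(=O)SCC)[C@H](O)c2cc(OC)c(O[Si](C(C)C)(C(C)C)C(C)C)c(OC)c2)c(OC)c1 | intermediate
12 | (1R,2S)-2-[2,6-dimethoxy-4-((E)-prop-1-enyl)phenoxy]-1-[3,5-dimethoxy-4-(triisopropylsilyloxy)phenyl]propane-1,3-diol | C/C=C/c1cc(OC)c(O[C@@H](CO)[C@H](O)c2cc(OC)c(O[Si](C(C)C)(C(C)C)C(C)C)c(OC)c2)c(OC)c1 | intermediate
13 | (2S,3R)-2-[2,6-dimethoxy-4-((E)-prop-1-enyl)phenoxy]-3-[3,5-dimethoxy-4-(triisopropylsilyloxy)phenyl]-3-hydroxypropyl 4-methylbenzenesulfonate | C/C=C/c1cc(OC)c(O[C@@H](COS(=O)(=O)c3ccc(C)cc3)[C@H](O)c2cc(OC)c(O[Si](C(C)C)(C(C)C)C(C)C)c(OC)c2)c(OC)c1 | intermediate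
14 | (1R,2S)-2-[2,6-dimethoxy-4-((E)-prop-1-enyl)phenoxy]-1-[3,5-dimethoxy-4-(triisopropylsilyloxy)phenyl]propan-1-ol | C/C=C/c1cc(OC)c(O[C@@H](C)[C@H](O)c2cc(OC)c(O[Si](C(C)C)(C(C)C)C(C)C)c(OC)c2)c(OC)c1 | intermediate
15 | 4-[(1R,2S)-2-[2,6-dimethoxy-4-((E)-prop-1-enyl)phenoxy]-1-hydroxypropyl]-2,6-dimethoxyphenol | C/C=C/c1cc(OC)c(O[C@@H](C)[C@H](O)c2cc(OC)c(O)c(OC)c2)c(OC)c1 | target

Total step count: 9. Longest linear sequence: 8 steps (steps 1, 2, 3, 5, 6, 7, 8, 9 from phenol 1); the aldehyde arm adds step 4 before the convergence.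

Steps most likely to fail

Step 5 (proposed new method). The anti topicity may erode or invert if the hindered, weakly basic aryloxy oxygen does not coordinate tin, or if the ketene acetal from step 3 is not geometrically pure. Facial discrimination may also fall with the electron-rich aldehyde, and the absolute sense rests on analogy, so it is to be confirmed on 11 before going on.

The fallback sets out from 1 and comes back at 14; it takes C8 from the chiral pool and sets C7 by 1,2-induction, using known reactions only. Mitsunobu etherification of 1 with methyl (R)-lactate (PPh3, DIAD, THF, 0 °C → rt) should give, with inversion, methyl (2S)-2-[2,6-dimethoxy-4-((E)-prop-1-enyl)phenoxy]propanoate F1. Treatment with MeNHOMe·HCl and iPrMgCl (THF, −20 °C) would convert it into the Weinreb amide (2S)-2-[2,6-dimethoxy-4-((E)-prop-1-enyl)phenoxy]-N-methoxy-N-methylpropanamide F2. Separately, commercial 4-bromo-2,6-dimethoxyphenol is silylated (iPr3SiCl, imidazole, DMF) to (4-bromo-2,6-dimethoxyphenoxy)triisopropylsilane F3. Bromine–lithium exchange (n-BuLi, THF, −78 °C) gives [3,5-dimethoxy-4-(triisopropylsilyloxy)phenyl]lithium F4, which should acylate with F2 to the ketone (2S)-2-[2,6-dimethoxy-4-((E)-prop-1-enyl)phenoxy]-1-[3,5-dimethoxy-4-(triisopropylsilyloxy)phenyl]propan-1-one F5. Chelation-controlled reduction with Zn(BH4)2 (Et2O, −20 °C), in which zinc bridges the carbonyl and aryloxy oxygens and hydride arrives on the side away from the methyl group, should give the erythro (1R,2S) alcohol 14.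

Step 6. The metal aldolate formed on deprotonation of the C7 hydroxyl may undergo retro-aldol cleavage, or C8 may epimerise, before the thioester carbonyl is reduced.

The fallback sets out from 11 and comes back at 12; it removes the strongly basic hydride from the thioester stage. A Fukuyama reduction (Et3SiH, Pd on CaCO3 poisoned with Pb(OAc)2, acetone, rt) should convert the S-ethyl thioester under neutral conditions into (2R,3R)-2-[2,6-dimethoxy-4-((E)-prop-1-enyl)phenoxy]-3-[3,5-dimethoxy-4-(triisopropylsilyloxy)phenyl]-3-hydroxypropanal F6, sparing the propenyl group. This is reduced at once with NaBH4 (MeOH, −20 °C) to diol 12.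

Step 8. Under the basic hydride the C7 alkoxide may displace the tosylate intramolecularly (oxetane formation) faster than hydride is delivered to C9.

The fallback sets out from 13 and comes back at 15; it removes the internal nucleophile instead of trying to outrun it. Silylation of the C7 hydroxyl (Et3SiOTf, 2,6-lutidine, CH2Cl2, −78 °C) would give (2S,3R)-2-[2,6-dimethoxy-4-((E)-prop-1-enyl)phenoxy]-3-[3,5-dimethoxy-4-(triisopropylsilyloxy)phenyl]-3-(triethylsilyloxy)propyl 4-methylbenzenesulfonate F7. LiBHEt3 (THF, 0 °C → rt) would then reduce the tosylate to triethyl{(1R,2S)-2-[2,6-dimethoxy-4-((E)-prop-1-enyl)phenoxy]-1-[3,5-dimethoxy-4-(triisopropylsilyloxy)phenyl]propoxy}silane F8. Bu4NF/AcOH (THF, rt) removes both silyl groups in one operation to give 15.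

Further compounds
F1 | step 5 | methyl (2S)-2-[2,6-dimethoxy-4-((E)-prop-1-enyl)phenoxy]propanoate | C/C=C/c1cc(OC)c(O[C@@H](C)C(=O)OC)c(OC)c1
F2 | step 5 | (2S)-2-[2,6-dimethoxy-4-((E)-prop-1-enyl)phenoxy]-N-methoxy-N-methylpropanamide | C/C=C/c1cc(OC)c(O[C@@H](C)C(=O)N(C)OC)c(OC)c1
F3 | step 5 | (4-bromo-2,6-dimethoxyphenoxy)triisopropylsilane | CC(C)[Si](Oc1c(OC)cc(Br)cc1OC)(C(C)C)C(C)C
F4 | step 5 | [3,5-dimethoxy-4-(triisopropylsilyloxy)phenyl]lithium | [Li]c1cc(OC)c(O[Si](C(C)C)(C(C)C)C(C)C)c(OC)c1
F5 | step 5 | (2S)-2-[2,6-dimethoxy-4-((E)-prop-1-enyl)phenoxy]-1-[3,5-dimethoxy-4-(triisopropylsilyloxy)phenyl]propan-1-one | C/C=C/c1cc(OC)c(O[C@@H](C)C(=O)c2cc(OC)c(O[Si](C(C)C)(C(C)C)C(C)C)c(OC)c2)c(OC)c1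
F6 | step 6 | (2R,3R)-2-[2,6-dimethoxy-4-((E)-prop-1-enyl)phenoxy]-3-[3,5-dimethoxy-4-(triisopropylsilyloxy)phenyl]-3-hydroxypropanal | C/C=C/c1cc(OC)c(O[C@@H](C=O)[C@H](O)c2cc(OC)c(O[Si](C(C)C)(C(C)C)C(C)C)c(OC)c2)c(OC)c1
F7 | step 8 | (2S,3R)-2-[2,6-dimethoxy-4-((E)-prop-1-enyl)phenoxy]-3-[3,5-dimethoxy-4-(triisopropylsilyloxy)phenyl]-3-(triethylsilyloxy)propyl 4-methylbenzenesulfonate | C/C=C/c1cc(OC)c(O[C@@H](COS(=O)(=O)c3ccc(C)cc3)[C@H](O[Si](CC)(CC)CC)c2cc(OC)c(O[Si](C(C)C)(C(C)C)C(C)C)c(OC)c2)c(OC)c1
F8 | step 8 | triethyl{(1R,2S)-2-[2,6-dimethoxy-4-((E)-prop-1-enyl)phenoxy]-1-[3,5-dimethoxy-4-(triisopropylsilyloxy)phenyl]propoxy}silane | C/C=C/c1cc(OC)c(O[C@@H](C)[C@H](O[Si](CC)(CC)CC)c2cc(OC)c(O[Si](C(C)C)(C(C)C)C(C)C)c(OC)c2)c(OC)c1
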